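**Retrosynthetic overview** (herboxidiene numbering, C1 = CO2H … C19)

1. Herboxidiene ⇐ ester hydrolysis ⇐ C18‑OH‑directed epoxidation of C14=C15 ⇐ Suzuki coupling at C9–C10 of a pyranyl vinyl bromide (C1–C9) with a vinylboronate (C10–C19).
2. C10–C19 ⇐ Ireland–Claisen (C12, E‑C14=C15) ⇐ Evans–Tishchenko (C17 plus the propionate) ⇐ anti‑aldol with methacrolein (C15, C16) ⇐ (R)‑α‑benzoyloxy ethyl ketone.
3. Key step: that ketone is made from symmetric pentan‑3‑one by one enantioselective α‑benzoyloxylation with dibenzoyl peroxide. This single symmetry‑breaking event (C18) is relayed to every other stereocentre of the side chain.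
4. C1–C9 ⇐ oxa‑Michael ring closure ⇐ lactol (hydroformylation) ⇐ anti‑crotylation of (E)‑3‑bromo‑2‑methylacrolein (from methacrolein).
5. Ring order: tetrahydropyran first (before coupling), epoxide last (after coupling).

Assumption: catalysts, the Ipc‑boron reagent and Cl2CHBpin are purchased, and a one‑pot operation counts as one step.

---

**Side chain (C10–C19)**

Step 1
Reactants: 1 pentan‑3‑one; 2 dibenzoyl peroxide
Product: 3 (R)‑3‑oxopentan‑2‑yl benzoate
Conditions: 9‑amino‑9‑deoxy‑epi‑cinchona primary amine (10 mol %), Cl3CCO2H (20 mol %), BHT, 1 (5 equiv), THF, 25 °C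
Reagents that add atoms: none (the benzoyloxy group comes from reactant 2)
Why: Proposed new method: the chiral primary‑amine salt forms an enamine of 1 whose β‑carbon attacks the peroxide O–O bond on one face, converting one enantiotopic α‑H of the symmetric ketone into C18–OBz (R; the quinine or quinidine pseudo‑enantiomer is chosen empirically to give R, and ee is upgraded by crystallising 5); the closest known reactions are the cinchona‑amine α‑benzoyloxylation of cyclic ketones with this peroxide and the proline/nitrosobenzene α‑aminoxylation of ketones.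

Step 2
Reactants: 3; 4 methacrolein
Product: 5 (2R,4S,5R)‑5‑hydroxy‑4,6‑dimethyl‑3‑oxohept‑6‑en‑2‑yl benzoate
Conditions: (c‑Hex)2BCl, Me2NEt, Et2O, −78 → 0 °C; 4, −78 → −20 °C; H2O2, MeOH/pH 7 buffer
Reagents that add atoms: none
Why: Paterson boron anti‑aldol: the (E)‑enol borinate reacts through a chair transition state on the face bearing the benzoate, giving the 4,5‑anti/2,4‑syn adduct and so setting C16 and C15.

Step 3
Reactants: 5; 6 propanal
Product: 7 (3R,4R,5R,6R)‑6‑(benzoyloxy)‑5‑hydroxy‑2,4‑dimethylhept‑1‑en‑3‑yl propanoate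
Conditions: EtCHO (6 equiv), SmI2 (0.3 equiv, premixed with EtCHO to form the Sm(III) catalyst), THF, −10 °C
Reagents that add atoms: none (the propanoyl group comes from reactant 6)
Why: Evans–Tishchenko reduction: the Sm‑bound hemiacetal of the C15 alcohol delivers hydride intramolecularly to the C17 ketone, giving the 1,3‑anti diol monoester, which sets C17 and installs the C15 propionate in one step.

Step 4
Reactants: 7
Product: 8 (3R,4S,5R,6R)‑6‑(benzoyloxy)‑5‑methoxy‑2,4‑dimethylhept‑1‑en‑3‑yl propanoate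
Conditions: Me3OBF4, Proton‑sponge, CH2Cl2, 0 °C → rt
Reagents that add atoms: trimethyloxonium tetrafluoroborate, C[O+](C)C.F[B-](F)(F)F
Why: Meerwein O‑methylation (SN2 on Me3O+) under near‑neutral conditions, so neither ester migrates and no stereocentre is touched (the C4 descriptor changes only through CIP priorities).

Step 5
Reactants: 8
Product: 9 (2S,4E,6S,7R,8R)‑8‑(benzoyloxy)‑7‑methoxy‑2,4,6‑trimethylnon‑4‑enoic acid
Conditions: LDA, TMSCl/Et3N, THF, −78 °C → rt; 1 M HCl
Reagents that add atoms: none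
Why: Ireland–Claisen [3,3] rearrangement: LDA/THF gives the (E)‑silyl ketene acetal, and the chair transition state with the C16 chain equatorial transfers the C15 configuration to C12 (S) and forms the (E)‑C14=C15 alkene.

Step 6
Reactants: 9
Product: 10 (2S,4E,6S,7R,8R)‑7‑methoxy‑2,4,6‑trimethylnon‑4‑ene‑1,8‑diol
Conditions: LiAlH4, THF, 0 °C → rt
Reagents that add atoms: none
Why: Hydride reduction of the acid to the primary alcohol with simultaneous cleavage of the benzoate; the isolated alkene and methyl ether are inert.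

Step 7
Reactants: 10
Product: 11 (2S,4E,6S,7R,8R)‑8‑hydroxy‑7‑methoxy‑2,4,6‑trimethylnon‑4‑enal
Conditions: TEMPO (10 mol %), PhI(OAc)2, CH2Cl2, rt
Reagents that add atoms: none
Why: Oxoammonium (TEMPO) oxidation is selective for the primary over the secondary alcohol and is non‑basic, so C12 does not epimerise.

Step 8
Reactants: 11
Product: 12 (2R,3R,4S,5E,8S,9E)‑3‑methoxy‑4,6,8‑trimethyl‑10‑(4,4,5,5‑tetramethyl‑1,3,2‑dioxaborolan‑2‑yl)deca‑5,9‑dien‑2‑ol
Conditions: Cl2CHB(pin), CrCl2, LiI, THF, rt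
Reagents that add atoms: 2‑(dichloromethyl)‑4,4,5,5‑tetramethyl‑1,3,2‑dioxaborolane, ClC(Cl)B1OC(C)(C)C(C)(C)O1
Why: Takai‑type gem‑dichromium olefination (boron variant) converts the aldehyde directly into the (E)‑alkenylboronate and tolerates the free C18 alcohol.

**Pyran fragment (C1–C9)**

Step 9
Reactants: 4 methacrolein
Product: 13 (E)‑3‑bromo‑2‑methylprop‑2‑enal
Conditions: Br2, CH2Cl2, −78 → 0 °C; then Et3N, 0 °C → rt
Reagents that add atoms: bromine, BrBr
Why: Bromine addition then E2 dehydrobromination of the tertiary bromide gives the conjugated β‑bromoenal, (E) under thermodynamic control.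

Step 10
Reactants: 13
Product: 14 (1E,3S,4S)‑1‑bromo‑2,4‑dimethylhexa‑1,5‑dien‑3‑ol
Conditions: (E)‑crotyl‑B(Ipc)2 [trans‑but‑2‑ene, n‑BuLi/KOt‑Bu; (−)‑Ipc2BOMe, from (+)‑α‑pinene; BF3·OEt2], THF, −78 °C; NaBO3 work‑up
Reagents that add atoms: (E)‑crotyldiisopinocampheylborane, C/C=C/CB(C1CC2CC(C1C)C2(C)C)C1CC2CC(C1C)C2(C)C (Ipc stereodescriptors omitted; crotyl unit from trans‑but‑2‑ene)
Why: Brown asymmetric crotylboration: the closed chair transition state makes the (E)‑crotyl reagent give the C6/C7 anti product, and the (+)‑α‑pinene‑derived Ipc ligands direct attack to the si face of the aldehyde, giving (3S,4S).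

Step 11
Reactants: 14
Product: 15 (5S,6S)‑6‑[(E)‑1‑bromoprop‑1‑en‑2‑yl]‑5‑methyloxan‑2‑ol (anomer mixture)
Conditions: Rh(acac)(CO)2 (1 mol %), BIPHEPHOS (2 mol %), CO/H2 (1:1, 10 bar), THF, 60 °C
Reagents that add atoms: carbon monoxide, [C-]#[O+] (with H2)
Why: Linear‑selective Rh‑catalysed hydroformylation of the terminal alkene, after which the δ‑hydroxy aldehyde closes to the lactol; the trisubstituted vinyl bromide is not a hydroformylation substrate.

Step 12
Reactants: 15
Product: 16 methyl 2‑[(2R,5S,6S)‑6‑[(E)‑1‑bromoprop‑1‑en‑2‑yl]‑5‑methyloxan‑2‑yl]acetate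
Conditions: Ph3P=CHCO2Me, PhMe, 80 °C; then DBU (or cat. t‑BuOK), rt, equilibrating
Reagents that add atoms: methyl (triphenylphosphoranylidene)acetate, COC(=O)C=P(c1ccccc1)(c1ccccc1)c1ccccc1
Why: Wittig olefination of the open hydroxy‑aldehyde gives the (E)‑enoate, and 6‑exo oxa‑Michael addition under thermodynamic control gives the all‑equatorial 2,6‑cis tetrahydropyran (C3 R).

**Union and endgame**

Step 13
Reactants: 12; 16
Product: 17 methyl 2‑[(2R,5S,6S)‑6‑[(2E,4E,6S,8E,10S,11R,12R)‑12‑hydroxy‑11‑methoxy‑6,8,10‑trimethyltrideca‑2,4,8‑trien‑2‑yl]‑5‑methyloxan‑2‑yl]acetate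
Conditions: Pd(PPh3)4 (5 mol %), TlOEt, THF/H2O (3:1), rt
Reagents that add atoms: none
Why: Suzuki–Miyaura sp2–sp2 coupling proceeds with retention of both alkene geometries to give the (E,E)‑diene; the ester and free alcohol are tolerated.

Step 14
Reactants: 17
Product: 18 herboxidiene methyl ester
Conditions: VO(acac)2 (10 mol %), t‑BuOOH, CH2Cl2, −15 → 0 °C
Reagents that add atoms: tert‑butyl hydroperoxide, CC(C)(C)OO
Why: Hydroxyl‑directed vanadium epoxidation: the C18‑OH‑bound peroxovanadium delivers oxygen to the bishomoallylic C14=C15 alkene on the face fixed by the C16–C18 stereotriad (14R,15R), leaving the undirected diene untouched.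

Step 15
Reactants: 18
Product: 19 herboxidiene
Conditions: Me3SnOH, ClCH2CH2Cl, 80 °C; mild acidic work‑up
Reagents that add atoms: trimethyltin hydroxide, C[Sn](C)(C)O
Why: Near‑neutral organotin ester hydrolysis (acyl substitution) spares the epoxide and all stereocentres.

---

**Compound list**

1 | pentan‑3‑one | CCC(=O)CC | starting material
2 | dibenzoyl peroxide | O=C(OOC(=O)c1ccccc1)c1ccccc1 | starting material
3 | (R)‑3‑oxopentan‑2‑yl benzoate | CCC(=O)[C@@H](C)OC(=O)c1ccccc1 | intermediate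
4 | methacrolein | C=C(C)C=O | starting material
5 | (2R,4S,5R)‑5‑hydroxy‑4,6‑dimethyl‑3‑oxohept‑6‑en‑2‑yl benzoate | C=C(C)[C@H](O)[C@H](C)C(=O)[C@@H](C)OC(=O)c1ccccc1 | intermediate
6 | propanal | CCC=O | starting material
7 | (3R,4R,5R,6R)‑6‑(benzoyloxy)‑5‑hydroxy‑2,4‑dimethylhept‑1‑en‑3‑yl propanoate | C=C(C)[C@H](OC(=O)CC)[C@H](C)[C@@H](O)[C@@H](C)OC(=O)c1ccccc1 | intermediate
8 | (3R,4S,5R,6R)‑6‑(benzoyloxy)‑5‑methoxy‑2,4‑dimethylhept‑1‑en‑3‑yl propanoate | C=C(C)[C@H](OC(=O)CC)[C@H](C)[C@@H](OC)[C@@H](C)OC(=O)c1ccccc1 | intermediate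
9 | (2S,4E,6S,7R,8R)‑8‑(benzoyloxy)‑7‑methoxy‑2,4,6‑trimethylnon‑4‑enoic acid | OC(=O)[C@@H](C)C/C(C)=C/[C@H](C)[C@@H](OC)[C@@H](C)OC(=O)c1ccccc1 | intermediate
10 | (2S,4E,6S,7R,8R)‑7‑methoxy‑2,4,6‑trimethylnon‑4‑ene‑1,8‑diol | OC[C@@H](C)C/C(C)=C/[C@H](C)[C@@H](OC)[C@@H](C)O | intermediate
11 | (2S,4E,6S,7R,8R)‑8‑hydroxy‑7‑methoxy‑2,4,6‑trimethylnon‑4‑enal | O=C[C@@H](C)C/C(C)=C/[C@H](C)[C@@H](OC)[C@@H](C)O | intermediate
12 | (2R,3R,4S,5E,8S,9E)‑3‑methoxy‑4,6,8‑trimethyl‑10‑(pinacolboryl)deca‑5,9‑dien‑2‑ol | CC1(C)OB(/C=C/[C@@H](C)C/C(C)=C/[C@H](C)[C@@H](OC)[C@@H](C)O)OC1(C)C | intermediate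
13 | (E)‑3‑bromo‑2‑methylprop‑2‑enal | O=C/C(C)=C/Br | intermediate
14 | (1E,3S,4S)‑1‑bromo‑2,4‑dimethylhexa‑1,5‑dien‑3‑ol | Br/C=C(\C)[C@@H](O)[C@@H](C)C=C | intermediate
15 | (5S,6S)‑6‑[(E)‑1‑bromoprop‑1‑en‑2‑yl]‑5‑methyloxan‑2‑ol | Br/C=C(\C)[C@H]1OC(O)CC[C@@H]1C | intermediate
16 | methyl 2‑[(2R,5S,6S)‑6‑[(E)‑1‑bromoprop‑1‑en‑2‑yl]‑5‑methyloxan‑2‑yl]acetate | Br/C=C(\C)[C@H]1O[C@@H](CC(=O)OC)CC[C@@H]1C | intermediate
17 | 14,15‑deoxy (alkene) herboxidiene methyl ester | CO[C@H]([C@@H](C)/C=C(\C)C[C@H](C)/C=C/C=C(\C)[C@H]1O[C@@H](CC(=O)OC)CC[C@@H]1C)[C@@H](C)O | intermediate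
18 | herboxidiene methyl ester | CO[C@H]([C@@H](C)[C@H]1O[C@]1(C)C[C@H](C)/C=C/C=C(\C)[C@H]1O[C@@H](CC(=O)OC)CC[C@@H]1C)[C@@H](C)O | intermediate
19 | herboxidiene | CO[C@H]([C@@H](C)[C@H]1O[C@]1(C)C[C@H](C)/C=C/C=C(\C)[C@H]1O[C@@H](CC(=O)O)CC[C@@H]1C)[C@@H](C)O | target

---

**Step count:** 15 steps in total. Longest linear sequence: 11 steps (1–8, then 13–15).

**Three steps most likely to fail, with fallbacks**

- **Step 1 (enantioselective benzoyloxylation of an acyclic ketone).** Risks are slow enamine formation, catalyst N‑oxidation by the peroxide and modest ee. Fallback: give up the catalytic desymmetrisation and make 3 from the chiral pool ((R)‑lactate ester → Weinreb amide → EtMgBr → Bz2O), which adds two steps.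
- **Step 3 (Evans–Tishchenko on an α′‑benzoyloxy ketone).** Sm(II) may cleave the α‑acyloxy ketone, or an acyl group may migrate. Fallback: Evans–Saksena anti‑reduction (Me4NBH(OAc)3) to the 1,3‑anti diol, then an orthoester Johnson–Claisen (EtC(OEt)3, cat. EtCO2H, heat), which can only engage the allylic C15‑OH, then methylation of C17‑OH. The C12 selectivity would be lower than with the Ireland–Claisen.
- **Step 11 (hydroformylation next to a vinyl bromide).** Risks are branched aldehyde, alkene isomerisation or Rh insertion into C–Br. Fallback: 9‑BBN hydroboration/oxidation to the 1,5‑diol, TEMPO/PhI(OAc)2 to the δ‑lactone, addition of the lithium enolate of methyl acetate, and Et3SiH/BF3·OEt2 reduction of the resulting lactol to the same 2,6‑cis pyran 16.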